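## Analysis of the target

The target is a tetracycle. A 3,4-dihydro-2H-pyran (O1, C2–C6) is fused through its enol-ether bond C5=C6 to the central ring of a dibenzo[b,f]oxepine: C5 carries ring A through A1, C6 carries ring B through B1, and A2 and B2 are joined by the diaryl ether oxygen. Ring A is a resorcinol unit with a free hydroxyl at A4 and a prenyl group at A5. Ring B has one free hydroxyl at B4, para to B1. C2 bears a methyl group and a 4-methylpent-3-enyl chain. There are two adjacent stereocentres, both S: the quaternary ether carbon C2 and the secondary carbinol C3. Their relative arrangement is that of two oxygens added anti across the (Z)-2,3-double bond of nerol, which also contains the complete C10 chain. Sensitive functions are the tetrasubstituted enol ether (protic acid, electrophiles), two trisubstituted olefins (acid, halogens, hydrogenation, metathesis), the ortho-prenylphenol (acid-induced chroman formation) and two electron-rich phenols (oxidants). The difficulty lies in the tetrasubstituted enol ether embedded in a seven-membered diaryl ether, in placing the ether oxygen on the correct carbon of ring B, and in keeping four oxygen functions apart. The strategy rests on one feature: ring B is bound through two neighbouring carbons, B2 to oxygen and B1 to C6, which is the 1,2-pattern an aryne leaves when a nucleophile and an electrophile add across it.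

## Retrosynthetic reasoning

27 is traced to 26, in which the C3 oxygen carries a tert-butyldimethylsilyl (TBS) group and the A4 and B4 oxygens carry 2-(trimethylsilyl)ethoxymethyl (SEM) groups. All three are cleaved through silicon, so one basic fluoride treatment frees 27 without exposing the enol ether or the prenylphenol to acid. Plain aryl silyl ethers were not used on the phenols: the fluoride that releases the aryne earlier in the route would cleave them and set competing phenoxides free. The SEM acetal resists fluoride at moderate temperature and yields only on heating.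

The hydrogen at B6 of 26 is replaced by bromine, giving 25. The bromine is a control element for the aryne step only. It is removed by halogen–metal exchange once no carbonyl group is left in the molecule.

In 25 the O1–C6 bond is cut. The enol ether is the cyclodehydration product of δ-hydroxy ketone 24, in which the tertiary hydroxyl at C2 faces a ketone at C6. C5 is the only carbon that can lose a proton, so the double bond can only form where it is needed.

24 is traced to enone 23 by adding a C4=C5 double bond. This costs one conjugate reduction later, but it allows the fragment that delivers C6 to be an α,β-unsaturated lactone without an α-hydrogen.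

The key disconnection cuts O–B2 and B1–C6 of 23 at once. The C6 carbonyl with O1 attached is a lactone, so the precursor is hydroxyaryl lactone 16. Ring B becomes aryne 22, generated from silyl triflate 21. Forward, the A2 phenoxide adds to the aryne and the resulting B1 anion attacks the lactone carbonyl, expelling O1 as the tertiary alkoxide. Cutting here joins two fragments of similar size and closes the oxepine in the same operation. Of the two silyl triflates that give 22, the one with the triflate next to bromine is used, because it comes from symmetrical 17 without any regiochemical choice.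

16 is cut at the A1–C5 bond (C3 of the lactone) into iodolactone 10 and boronate 15. Ring A therefore enters late by cross-coupling. It is not carried through the chain-building steps, and no hindered tertiary alcohol has to be acylated by an arylacetic acid.

10 comes from lactone 9 by α-iodination. 9 is opened at the ring ester bond and at the C3=C4 double bond (lactone numbering) to aldehyde 7. Forward, a (Z)-selective olefination gives enoate 8, whose ester is cis to the chain and is captured by the tertiary hydroxyl.

7 is the oxidation product of primary alcohol 6, which comes from triol 4 through bis-silyl ether 5. The secondary hydroxyl (C3 of the target) must keep its TBS group to the end. Left free, it would compete with the tertiary hydroxyl in the later ring closures.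

4 carries both stereocentres. A cis-epoxide of nerol (1) has the two oxygens syn, but the target needs them anti. Epoxy alcohol 2 is therefore isomerised by Payne rearrangement to terminal epoxide 3, which inverts C2 (C3 of the target) and leaves C3 (C2 of the target) untouched. Opening of 3 at the primary carbon gives 4. The chiral ligand is taken from the enantiomeric series that gives (2R,3S)-2.

15 is traced through bromophenol 14 to mono-SEM ether 12 and on to symmetrical 11 and prenyl bromide 13. Monoprotection of 11 distinguishes the two oxygens. The SEM ether then directs metalation to its own ortho bromine, which becomes the prenyl group, and the bromine next to the free hydroxyl becomes boron.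

21 is traced through phenoxide 20 and silyl ether 19 to mono-SEM ether 18 and symmetrical 17. The two bromines of 17 are equivalent: one is converted into the trimethylsilyl group by an oxygen-to-carbon silyl shift and the other stays as the control element.

## Alternatives that were turned down

Alternative 1: The C2–C3 bond is cut and both stereocentres are traced to a strained oxetane. Forward, irradiation of vinyl 4-oxopentanoate A2 adds the ketone carbonyl across the vinyl ester double bond in an intramolecular Paternò–Büchi reaction. This forms the C2–C3 bond and a temporary O1–C4 bond and gives the oxetane-fused lactone A1.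
- For: the cis ring fusion fixes the relative configuration of C2 and C3 in one step from an achiral ester. On that point it is shorter than the five operations the chosen route needs from 1 to 7.
- Against: A1 is racemic unless the photoreaction is made enantioselective. An n,π* ketone adds only sluggishly to an electron-poor enol ester. A1 contains neither the terpenoid chain nor either arene, so the homoprenyl olefin must be built from the lactone carbonyl, the oxetane must be opened at C4 by a carbon nucleophile carrying ring A, and the whole dibenzoxepine is still to be made.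
- Comparison: it solves the part of the target that nerol supplies for free and leaves the hard part untouched. The chosen strategy spends its key step on the enol ether and the seven-membered diaryl ether.

Alternative 2: The enol ether double bond C5=C6 is cut back to two carbonyl groups. Forward, low-valent titanium from TiCl3 and Zn–Cu couples the ketone carbonyl beside ring A with the aroate carbonyl of ring B in open-chain keto ester A4. This closes the dihydropyran and gives A3. The oxepine would be closed afterwards by copper-mediated etherification between the A2 oxygen and the B2 bromide.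
- For: the tetrasubstituted enol ether is made directly in its final oxidation state, where the chosen route needs a conjugate reduction and a cyclodehydration. Ring B carries its substituents in fixed positions, so no regiochemical question arises. On both points it is stronger.
- Against: A4 requires acylation of the hindered tertiary C2 hydroxyl by an ortho-substituted aroyl donor. Its ketone has a β-silyloxy group that can eliminate under Lewis-acidic titanium. Ketone–ester coupling competes with intermolecular ketone–ketone coupling and needs high dilution and a large excess of metal. The aryl bromide needed for the later etherification is exposed to a strong reductant.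
- Comparison: the chosen strategy forms the diaryl ether and the B1–C6 bond together under non-reducing conditions and leaves the pyran closure to a mild acid-catalysed dehydration.

Alternative 3: The A2–O bond is cut with ring A in dearomatised form, as a 4-alkyl-4-methoxycyclohexadienone. Forward, K2CO3 in methanol releases the B2 phenoxide, which adds to the unsubstituted dienone carbon A2 and closes the oxepine. Acid then removes methanol twice, rearomatising ring A and creating the C5=C6 enol ether, to give A5.
- For: it is metal-free, the oxygen is delivered to a position defined by the dienone, and no bromine has to be carried and removed. Here too the alternative is stronger.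
- Against: the oxidative dearomatisation of a ring A bearing a prenyl group is unselective, since such oxidants also attack trisubstituted olefins. The oxa-Michael closure is a reversible seven-membered ring formation next to a quaternary carbon. Basic methanol also cleaves aryl silyl ethers, so the B4 protection of A5 would not survive as drawn. The acid step risks a dienone–phenol shift of the C5 substituent and exposes the prenylphenol to acid. The C5–A1 and C6–B1 bonds must already exist, so the full skeleton with extra, later destroyed stereocentres has to be assembled first.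
- Comparison: the chosen strategy joins a ring-A lactone and a ring-B aryne convergently and forms both bonds to ring B at once, at the price of one bromine removed later.

Key step: step 14

Remark: 4,6-dibromobenzene-1,3-diol (11) and 2,6-dibromobenzene-1,4-diol (17) are taken as purchasable; atom labels are pyran O1, C2–C6, ring A A1–A6 (A1 on C5, A2 ether oxygen) and ring B B1–B6 (B1 on C6, B2 ether oxygen).

## Steps

Step 1
Reactants: 1 nerol, (2Z)-3,7-dimethylocta-2,6-dien-1-ol
Product: 2 [(2R,3S)-3-methyl-3-(4-methylpent-3-en-1-yl)oxiran-2-yl]methanol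
Conditions: Ti(OiPr)4 (cat.), D-(−)-diethyl tartrate (cat.), t-BuOOH, 4 Å MS, CH2Cl2, −20 °C
Reagents that add atoms: tert-butyl hydroperoxide, CC(C)(C)OO
Why: Sharpless asymmetric epoxidation; the allylic hydroxyl binds titanium, so only the 2,3-olefin reacts and the 6,7-olefin is untouched. With the D-(−)-tartrate ligand oxygen should be delivered to the face that gives the (2R,3S)-cis-epoxide, which fixes C3 (C2 of the target) directly and C2 (C3 of the target) after one inversion.

Step 2
Reactants: 2 [(2R,3S)-3-methyl-3-(4-methylpent-3-en-1-yl)oxiran-2-yl]methanol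
Product: 4 (2S,3S)-3,7-dimethyloct-6-ene-1,2,3-triol, via Payne-rearranged terminal epoxy alcohol 3 (not isolated)
Conditions: NaOH (0.5 M aq.), t-BuOH, 75 °C
Reagents that add atoms: water, O
Why: Payne rearrangement followed by hydroxide opening; the C1 alkoxide displaces the epoxide oxygen at C2 with inversion to give 3, which hydroxide opens at its primary carbon. C3 is never attacked, so the anti (2S,3S)-triol should result.

Step 3
Reactants: 4 (2S,3S)-3,7-dimethyloct-6-ene-1,2,3-triol
Product: 5 (2S,3S)-1,2-bis[(tert-butyldimethylsilyl)oxy]-3,7-dimethyloct-6-en-3-ol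
Conditions: TBSCl (2.5 equiv), imidazole, DMF, 40 °C
Reagents that add atoms: tert-butyldimethylsilyl chloride, CC(C)(C)[Si](C)(C)Cl
Why: Silylation with a silyl chloride and imidazole protects the primary and secondary hydroxyls; the tertiary hydroxyl does not react under these conditions.

Step 4
Reactants: 5 (2S,3S)-1,2-bis[(tert-butyldimethylsilyl)oxy]-3,7-dimethyloct-6-en-3-ol
Product: 6 (2S,3S)-2-[(tert-butyldimethylsilyl)oxy]-3,7-dimethyloct-6-ene-1,3-diol
Conditions: HF·pyridine, pyridine, THF, 0 °C
Reagents that add atoms: none
Why: Selective desilylation; buffered HF·pyridine cleaves the unhindered primary silyl ether much faster than the secondary one flanked by a quaternary carbon.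

Step 5
Reactants: 6 (2S,3S)-2-[(tert-butyldimethylsilyl)oxy]-3,7-dimethyloct-6-ene-1,3-diol
Product: 7 (2R,3S)-2-[(tert-butyldimethylsilyl)oxy]-3-hydroxy-3,7-dimethyloct-6-enal
Conditions: Dess–Martin periodinane, NaHCO3, CH2Cl2, 0 °C to rt
Reagents that add atoms: none
Why: Dess–Martin oxidation under bicarbonate buffer; the tertiary alcohol and the olefin are inert and the α-silyloxy aldehyde should not epimerise (the descriptor at C2 changes only because the substituent priorities change).

Step 6
Reactants: 7 (2R,3S)-2-[(tert-butyldimethylsilyl)oxy]-3-hydroxy-3,7-dimethyloct-6-enal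
Product: 9 (5S,6S)-5-[(tert-butyldimethylsilyl)oxy]-6-methyl-6-(4-methylpent-3-en-1-yl)-5,6-dihydro-2H-pyran-2-one, via (Z)-hydroxy enoate 8 (not isolated)
Conditions: (CF3CH2O)2P(O)CH2CO2Me, KN(SiMe3)2, 18-crown-6, THF, −78 °C; then PPTS (cat.), toluene, 70 °C
Reagents that add atoms: methyl bis(2,2,2-trifluoroethyl)phosphonoacetate, COC(=O)CP(=O)(OCC(F)(F)F)OCC(F)(F)F
Why: Still–Gennari variant of the Horner–Wadsworth–Emmons reaction; the electron-poor phosphonate gives the kinetic (Z)-enoate 8, whose ester lies cis to the chain. The tertiary hydroxyl then closes the six-membered lactone under mild acid with loss of methanol; no stereocentre is formed.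

Step 7
Reactants: 9 (5S,6S)-5-[(tert-butyldimethylsilyl)oxy]-6-methyl-6-(4-methylpent-3-en-1-yl)-5,6-dihydro-2H-pyran-2-one
Product: 10 (5S,6S)-5-[(tert-butyldimethylsilyl)oxy]-3-iodo-6-methyl-6-(4-methylpent-3-en-1-yl)-5,6-dihydro-2H-pyran-2-one
Conditions: I2, pyridine/CH2Cl2 (1:1), 0 °C to rt
Reagents that add atoms: iodine, II
Why: Baylis–Hillman-type α-iodination; pyridine adds to the β-carbon, the enolate is iodinated and pyridine is expelled. Iodine adds only reversibly to the isolated trisubstituted olefin.

Step 8
Reactants: 11 4,6-dibromobenzene-1,3-diol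
Product: 12 2,4-dibromo-5-{[2-(trimethylsilyl)ethoxy]methoxy}phenol
Conditions: NaH (1.0 equiv), DMF, 0 °C; SEMCl (1.0 equiv)
Reagents that add atoms: 2-(trimethylsilyl)ethoxymethyl chloride, C[Si](C)(C)CCOCCl
Why: O-alkylation of the mono-phenoxide of a symmetrical diol; the two hydroxyls are equivalent, so the only issue is over-alkylation, which is handled by stoichiometry and by recycling recovered 11.

Step 9
Reactants: 12 2,4-dibromo-5-{[2-(trimethylsilyl)ethoxy]methoxy}phenol; 13 1-bromo-3-methylbut-2-ene
Product: 14 2-bromo-4-(3-methylbut-2-en-1-yl)-5-{[2-(trimethylsilyl)ethoxy]methoxy}phenol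
Conditions: n-BuLi (2.1 equiv), THF, −78 °C; CuBr·SMe2; 13, −78 to 0 °C; aq. NH4Cl
Reagents that add atoms: none
Why: The first equivalent of base deprotonates the phenol. The second should exchange the bromine ortho to the chelating SEM ether and not the one beside the phenoxide, and copper-mediated SN2 alkylation with the allylic bromide should give the linear prenyl arene.

Step 10
Reactants: 14 2-bromo-4-(3-methylbut-2-en-1-yl)-5-{[2-(trimethylsilyl)ethoxy]methoxy}phenol
Product: 15 4-(3-methylbut-2-en-1-yl)-2-(4,4,5,5-tetramethyl-1,3,2-dioxaborolan-2-yl)-5-{[2-(trimethylsilyl)ethoxy]methoxy}phenol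
Conditions: n-BuLi (1.05 equiv), then t-BuLi (2.1 equiv), THF, −78 °C; i-PrOBpin, −78 °C to rt; aq. NH4Cl
Reagents that add atoms: 2-isopropoxy-4,4,5,5-tetramethyl-1,3,2-dioxaborolane, CC(C)OB1OC(C)(C)C(C)(C)O1
Why: Dianion formation from a 2-bromophenol (O–H deprotonation, then bromine–lithium exchange) and borylation with an alkoxyboronate; the SEM ether and the prenyl group are inert at −78 °C.

Step 11
Reactants: 10 (5S,6S)-5-[(tert-butyldimethylsilyl)oxy]-3-iodo-6-methyl-6-(4-methylpent-3-en-1-yl)-5,6-dihydro-2H-pyran-2-one; 15 4-(3-methylbut-2-en-1-yl)-2-(4,4,5,5-tetramethyl-1,3,2-dioxaborolan-2-yl)-5-{[2-(trimethylsilyl)ethoxy]methoxy}phenol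
Product: 16 (5S,6S)-5-[(tert-butyldimethylsilyl)oxy]-3-[2-hydroxy-5-(3-methylbut-2-en-1-yl)-4-{[2-(trimethylsilyl)ethoxy]methoxy}phenyl]-6-methyl-6-(4-methylpent-3-en-1-yl)-5,6-dihydro-2H-pyran-2-one
Conditions: Pd(OAc)2 (cat.), SPhos, K3PO4, THF/H2O, 40 °C
Reagents that add atoms: none
Why: Suzuki–Miyaura coupling of an α-iodo enoate (fast oxidative addition) with an ortho-hydroxyarylboronate; the bulky electron-rich phosphine allows a low temperature, so lactone and boronate should survive. The phenoxide cannot displace the much more basic tertiary alkoxide from the lactone.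

Step 12
Reactants: 17 2,6-dibromobenzene-1,4-diol
Product: 18 2,6-dibromo-4-{[2-(trimethylsilyl)ethoxy]methoxy}phenol
Conditions: NaH (2.2 equiv), DMF, 0 °C; SEMCl (1.0 equiv); aq. NH4Cl
Reagents that add atoms: 2-(trimethylsilyl)ethoxymethyl chloride, C[Si](C)(C)CCOCCl
Why: Selective O-alkylation of a dianion; the unhindered, more basic 4-phenoxide should be alkylated in preference to the 1-phenoxide, which is flanked by two bromines and is the weaker nucleophile.

Step 13
Reactants: 18 2,6-dibromo-4-{[2-(trimethylsilyl)ethoxy]methoxy}phenol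
Product: 21 2-bromo-6-(trimethylsilyl)-4-{[2-(trimethylsilyl)ethoxy]methoxy}phenyl trifluoromethanesulfonate, via aryl trimethylsilyl ether 19 (not isolated), via lithium 2-bromo-6-silylphenoxide 20 (not isolated)
Conditions: (Me3Si)2NH, THF, 65 °C, evaporate; n-BuLi (1.05 equiv), THF, −100 to −78 °C; Tf2O, −100 to −78 °C
Reagents that add atoms: hexamethyldisilazane, C[Si](C)(C)N[Si](C)(C)C; trifluoromethanesulfonic anhydride, O=S(=O)(OS(=O)(=O)C(F)(F)F)C(F)(F)F
Why: Standard route to 2-(trimethylsilyl)aryl triflates: O-silylation, bromine–lithium exchange with 1,3 oxygen-to-carbon silyl shift (retro-Brook rearrangement), then O-triflation. The two bromines are equivalent, and the phenoxide 20 formed after the shift is inert to further exchange.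

Step 14
Reactants: 16 (5S,6S)-5-[(tert-butyldimethylsilyl)oxy]-3-[2-hydroxy-5-(3-methylbut-2-en-1-yl)-4-{[2-(trimethylsilyl)ethoxy]methoxy}phenyl]-6-methyl-6-(4-methylpent-3-en-1-yl)-5,6-dihydro-2H-pyran-2-one; 21 2-bromo-6-(trimethylsilyl)-4-{[2-(trimethylsilyl)ethoxy]methoxy}phenyl trifluoromethanesulfonate
Product: 23 (11Z)-9-bromo-11-[(2S,3S)-2-[(tert-butyldimethylsilyl)oxy]-3-hydroxy-3,7-dimethyloct-6-en-1-ylidene]-2-(3-methylbut-2-en-1-yl)-3,7-bis{[2-(trimethylsilyl)ethoxy]methoxy}dibenzo[b,f]oxepin-10(11H)-one, via aryne 22 (not isolated)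
Conditions: CsF (4 equiv), THF, 65 °C, slow addition of 21 (1.5 equiv)
Reagents that add atoms: none
Why: Proposed new method: fluoride attacks the trimethylsilyl group of 21 and triflate leaves, releasing aryne 22; the phenoxide of 16 (formed with fluoride as base) adds to the aryne carbon remote from bromine, which places the aryl anion at B1 beside the inductively stabilising bromine, and this anion attacks the lactone carbonyl in a 7-exo-trig closure of the oxepine; collapse of the tetrahedral intermediate expels the tertiary alkoxide, which takes up the proton released from the phenol. The closest known reaction type is the aryne O-arylation/acyl-capture annulation of salicylate esters to xanthones, which closes a six-membered ring on an acyclic ester; closure of a seven-membered ring on an unsaturated lactone has not been shown. No stereocentre is formed, the two existing ones are remote from the reacting atoms, and the exocyclic double bond keeps the geometry it had inside the lactone ring. Three selectivities are needed: regiochemistry of the phenoxide addition, secured by the bromine beside one aryne carbon and reinforced by the para acetal oxygen; acyl capture in place of protonation, secured by aprotic THF, slow release of the aryne and the absence of an α-hydrogen in the unsaturated lactone; and 1,2- over 1,4-attack on the enoate, favoured because the carbonyl carbon is the harder and less shielded site while the β-carbon is screened by the neighbouring silyloxy group and quaternary centre. The SEM acetals and the alkyl silyl ether should not be attacked by CsF in THF.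

Step 15
Reactants: 23 (11Z)-9-bromo-11-[(2S,3S)-2-[(tert-butyldimethylsilyl)oxy]-3-hydroxy-3,7-dimethyloct-6-en-1-ylidene]-2-(3-methylbut-2-en-1-yl)-3,7-bis{[2-(trimethylsilyl)ethoxy]methoxy}dibenzo[b,f]oxepin-10(11H)-one
Product: 24 9-bromo-11-[(2S,3S)-2-[(tert-butyldimethylsilyl)oxy]-3-hydroxy-3,7-dimethyloct-6-en-1-yl]-2-(3-methylbut-2-en-1-yl)-3,7-bis{[2-(trimethylsilyl)ethoxy]methoxy}dibenzo[b,f]oxepin-10(11H)-one (both C11 epimers)
Conditions: [(Ph3P)CuH]6 (0.5 equiv), H2O, benzene, rt
Reagents that add atoms: none
Why: Conjugate reduction by the phosphine copper hydride; hydride goes to the β-carbon (C4 of the target) and water protonates the copper enolate. Aryl bromide, isolated olefins and the ketone are not reduced; the new stereocentre at C5 is uncontrolled and is erased in the next step.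

Step 16
Reactants: 24 9-bromo-11-[(2S,3S)-2-[(tert-butyldimethylsilyl)oxy]-3-hydroxy-3,7-dimethyloct-6-en-1-yl]-2-(3-methylbut-2-en-1-yl)-3,7-bis{[2-(trimethylsilyl)ethoxy]methoxy}dibenzo[b,f]oxepin-10(11H)-one
Product: 25 the (2S,3S) tetracyclic enol ether: target skeleton with bromine at B6, TBS on the C3 oxygen and SEM on the A4 and B4 oxygens
Conditions: PPTS (cat.), 4 Å MS, toluene, 90 °C
Reagents that add atoms: none
Why: Acid-catalysed cyclodehydration; the tertiary hydroxyl adds to the ketone in a six-membered ring and water is lost towards C5, the only carbon with a hydrogen. Both C5 epimers should converge on the conjugated tetrasubstituted enol ether.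

Step 17
Reactants: 25 the B6-bromo tetracyclic enol ether
Product: 26 the (2S,3S) tetracyclic enol ether with hydrogen at B6, TBS on the C3 oxygen and SEM on the A4 and B4 oxygens
Conditions: t-BuLi (2.2 equiv), THF, −78 °C; MeOH
Reagents that add atoms: none
Why: Bromine–lithium exchange is faster than any deprotonation at −78 °C, and methanol protonates the aryllithium. There is no ortho silyloxy group that could migrate and no carbonyl group left to be attacked.

Step 18
Reactants: 26 the protected tetracyclic enol ether
Product: 27 the target, (2S,3S)-2-methyl-2-(4-methylpent-3-en-1-yl)-3-hydroxy-3,4-dihydro-2H-pyran fused at C5=C6 to the dibenzo[b,f]oxepine, with A4-OH, A5-prenyl and B4-OH (CNP0185870.1)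
Conditions: Bu4NF (excess), ethylenediamine, DMF, 70 °C; aq. NH4Cl
Reagents that add atoms: none
Why: Fluoride-mediated global deprotection; fluoride cleaves the secondary silyl ether and fragments both aryl SEM acetals (attack at silicon, loss of ethene and formaldehyde), and ethylenediamine traps the formaldehyde. The basic, non-acidic medium should leave the enol ether and the prenylphenol intact, and no stereocentre is touched.

## Compound list

1 | nerol, (2Z)-3,7-dimethylocta-2,6-dien-1-ol | CC(C)=CCC/C(C)=C\CO | starting material
2 | [(2R,3S)-3-methyl-3-(4-methylpent-3-en-1-yl)oxiran-2-yl]methanol | CC(C)=CCC[C@]1(C)O[C@@H]1CO | intermediate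
3 | (2S)-6-methyl-2-[(2S)-oxiran-2-yl]hept-5-en-2-ol | CC(C)=CCC[C@](C)(O)[C@@H]1CO1 | intermediate
4 | (2S,3S)-3,7-dimethyloct-6-ene-1,2,3-triol | CC(C)=CCC[C@](C)(O)[C@@H](O)CO | intermediate
5 | (2S,3S)-1,2-bis[(tert-butyldimethylsilyl)oxy]-3,7-dimethyloct-6-en-3-ol | CC(C)=CCC[C@](C)(O)[C@@H](O[Si](C)(C)C(C)(C)C)CO[Si](C)(C)C(C)(C)C | intermediate
6 | (2S,3S)-2-[(tert-butyldimethylsilyl)oxy]-3,7-dimethyloct-6-ene-1,3-diol | CC(C)=CCC[C@](C)(O)[C@@H](O[Si](C)(C)C(C)(C)C)CO | intermediate
7 | (2R,3S)-2-[(tert-butyldimethylsilyl)oxy]-3-hydroxy-3,7-dimethyloct-6-enal | CC(C)=CCC[C@](C)(O)[C@@H](O[Si](C)(C)C(C)(C)C)C=O | intermediate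
8 | methyl (2Z,4S,5S)-4-[(tert-butyldimethylsilyl)oxy]-5-hydroxy-5,9-dimethyldeca-2,8-dienoate | CC(C)=CCC[C@](C)(O)[C@@H](O[Si](C)(C)C(C)(C)C)/C=C\C(=O)OC | intermediate
9 | (5S,6S)-5-[(tert-butyldimethylsilyl)oxy]-6-methyl-6-(4-methylpent-3-en-1-yl)-5,6-dihydro-2H-pyran-2-one | CC(C)=CCC[C@]1(C)OC(=O)C=C[C@@H]1O[Si](C)(C)C(C)(C)C | intermediate
10 | (5S,6S)-5-[(tert-butyldimethylsilyl)oxy]-3-iodo-6-methyl-6-(4-methylpent-3-en-1-yl)-5,6-dihydro-2H-pyran-2-one | CC(C)=CCC[C@]1(C)OC(=O)C(I)=C[C@@H]1O[Si](C)(C)C(C)(C)C | intermediate
11 | 4,6-dibromobenzene-1,3-diol | Oc1cc(O)c(Br)cc1Br | starting material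
12 | 2,4-dibromo-5-{[2-(trimethylsilyl)ethoxy]methoxy}phenol | Oc1cc(OCOCC[Si](C)(C)C)c(Br)cc1Br | intermediate
13 | 1-bromo-3-methylbut-2-ene | CC(C)=CCBr | starting material
14 | 2-bromo-4-(3-methylbut-2-en-1-yl)-5-{[2-(trimethylsilyl)ethoxy]methoxy}phenol | Oc1cc(OCOCC[Si](C)(C)C)c(CC=C(C)C)cc1Br | intermediate
15 | 4-(3-methylbut-2-en-1-yl)-2-(4,4,5,5-tetramethyl-1,3,2-dioxaborolan-2-yl)-5-{[2-(trimethylsilyl)ethoxy]methoxy}phenol | Oc1cc(OCOCC[Si](C)(C)C)c(CC=C(C)C)cc1B1OC(C)(C)C(C)(C)O1 | intermediate
16 | (5S,6S)-5-[(tert-butyldimethylsilyl)oxy]-3-[2-hydroxy-5-(3-methylbut-2-en-1-yl)-4-{[2-(trimethylsilyl)ethoxy]methoxy}phenyl]-6-methyl-6-(4-methylpent-3-en-1-yl)-5,6-dihydro-2H-pyran-2-one | CC(C)=CCC[C@]1(C)OC(=O)C(=C[C@@H]1O[Si](C)(C)C(C)(C)C)c1cc(CC=C(C)C)c(OCOCC[Si](C)(C)C)cc1O | intermediate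
17 | 2,6-dibromobenzene-1,4-diol | Oc1cc(Br)c(O)c(Br)c1 | starting material
18 | 2,6-dibromo-4-{[2-(trimethylsilyl)ethoxy]methoxy}phenol | Oc1c(Br)cc(OCOCC[Si](C)(C)C)cc1Br | intermediate
19 | (2,6-dibromo-4-{[2-(trimethylsilyl)ethoxy]methoxy}phenoxy)trimethylsilane | C[Si](C)(C)Oc1c(Br)cc(OCOCC[Si](C)(C)C)cc1Br | intermediate
20 | lithium 2-bromo-6-(trimethylsilyl)-4-{[2-(trimethylsilyl)ethoxy]methoxy}phenoxide | [Li+].[O-]c1c(Br)cc(OCOCC[Si](C)(C)C)cc1[Si](C)(C)C | intermediate
21 | 2-bromo-6-(trimethylsilyl)-4-{[2-(trimethylsilyl)ethoxy]methoxy}phenyl trifluoromethanesulfonate | C[Si](C)(C)c1cc(OCOCC[Si](C)(C)C)cc(Br)c1OS(=O)(=O)C(F)(F)F | intermediate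
22 | 3-bromo-5-{[2-(trimethylsilyl)ethoxy]methoxy}benzyne (1,2-didehydrobenzene) | BrC1=CC(OCOCC[Si](C)(C)C)=CC#C1 | intermediate
23 | (11Z)-9-bromo-11-[(2S,3S)-2-[(tert-butyldimethylsilyl)oxy]-3-hydroxy-3,7-dimethyloct-6-en-1-ylidene]-2-(3-methylbut-2-en-1-yl)-3,7-bis{[2-(trimethylsilyl)ethoxy]methoxy}dibenzo[b,f]oxepin-10(11H)-one | CC(C)=CCC[C@](C)(O)[C@@H](O[Si](C)(C)C(C)(C)C)/C=C1\C(=O)c2c(Br)cc(OCOCC[Si](C)(C)C)cc2Oc2cc(OCOCC[Si](C)(C)C)c(CC=C(C)C)cc21 | intermediate
24 | 9-bromo-11-[(2S,3S)-2-[(tert-butyldimethylsilyl)oxy]-3-hydroxy-3,7-dimethyloct-6-en-1-yl]-2-(3-methylbut-2-en-1-yl)-3,7-bis{[2-(trimethylsilyl)ethoxy]methoxy}dibenzo[b,f]oxepin-10(11H)-one, both C11 epimers | CC(C)=CCC[C@](C)(O)[C@@H](O[Si](C)(C)C(C)(C)C)CC1C(=O)c2c(Br)cc(OCOCC[Si](C)(C)C)cc2Oc2cc(OCOCC[Si](C)(C)C)c(CC=C(C)C)cc21 | intermediate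
25 | (2S,3S) tetracyclic enol ether with B6-Br, C3-OTBS, A4-OSEM, A5-prenyl, B4-OSEM | CC(C)=CCC[C@]1(C)OC2=C(C[C@@H]1O[Si](C)(C)C(C)(C)C)c1cc(CC=C(C)C)c(OCOCC[Si](C)(C)C)cc1Oc1cc(OCOCC[Si](C)(C)C)cc(Br)c12 | intermediate
26 | (2S,3S) tetracyclic enol ether with C3-OTBS, A4-OSEM, A5-prenyl, B4-OSEM | CC(C)=CCC[C@]1(C)OC2=C(C[C@@H]1O[Si](C)(C)C(C)(C)C)c1cc(CC=C(C)C)c(OCOCC[Si](C)(C)C)cc1Oc1cc(OCOCC[Si](C)(C)C)ccc12 | intermediate
27 | CNP0185870.1, the (2S,3S) dihydropyran-fused dibenzo[b,f]oxepine with C3-OH, A4-OH, A5-prenyl, B4-OH | CC(C)=CCC[C@]1(C)OC2=C(C[C@@H]1O)c1cc(CC=C(C)C)c(O)cc1Oc1cc(O)ccc12 | target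

## Step count and least certain steps

Total step count: 18. Longest linear sequence: 13 steps (1 to 27 through steps 1–7, 11 and 14–18). Ring A (steps 8–10) and ring B (steps 12–13) are made in parallel.

**Step 14 (key step, proposed new method).** The aryl anion at B1 may be quenched before it reaches the lactone carbonyl. It can be protonated, or it can lose the neighbouring bromide, because a seven-membered acyl capture is slower than the six-membered one known for salicylates. Conjugate attack on the β-carbon and ene reaction of the aryne with the prenyl olefins are further competing processes. Fallback with known chemistry, setting out from 16: an Ullmann-type coupling (CuI, picolinic acid, K3PO4, DMSO, 80 °C) with 1-bromo-2-iodo-4-{[2-(trimethylsilyl)ethoxy]methoxy}benzene F1 (the SEM ether of the corresponding commercial bromoiodophenol) should react at the iodide only. This gives (5S,6S)-3-[2-(2-bromo-5-{[2-(trimethylsilyl)ethoxy]methoxy}phenoxy)-5-prenyl-4-{[2-(trimethylsilyl)ethoxy]methoxy}phenyl]-5-[(tert-butyldimethylsilyl)oxy]-6-methyl-6-(4-methylpent-3-en-1-yl)-5,6-dihydro-2H-pyran-2-one F2. Bromine–lithium exchange (t-BuLi, THF, −100 °C) then starts a Parham cyclisation on the lactone carbonyl and gives the bromine-free hydroxy enone F3. Reduction with [(Ph3P)CuH]6 gives the bromine-free ketone F4, and PPTS cyclodehydration returns to the route at 26. Regiochemistry is then fixed by the dihalide, at the price of two more steps.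

**Step 7.** Conjugate addition of pyridine to the β-carbon may stall, because that carbon is flanked by the silyloxy-bearing carbon and the quaternary centre, and iodination would then remain incomplete. Fallback, setting out from 7: olefination with methyl 2-bromo-2-[bis(2,2,2-trifluoroethoxy)phosphoryl]acetate F5 (made by bromination of the phosphonate of step 6) under KN(SiMe3)2 and 18-crown-6 should give methyl (2E,4S,5S)-2-bromo-4-[(tert-butyldimethylsilyl)oxy]-5-hydroxy-5,9-dimethyldeca-2,8-dienoate F6, with the ester cis to the chain. F6 lactonises under PPTS to (5S,6S)-3-bromo-5-[(tert-butyldimethylsilyl)oxy]-6-methyl-6-(4-methylpent-3-en-1-yl)-5,6-dihydro-2H-pyran-2-one F7. Suzuki–Miyaura coupling of F7 with 15 under the conditions of step 11 returns to the route at 16. The halogen is then introduced with the olefin and not onto it.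

**Step 9.** Regiocontrol of the bromine–lithium exchange may be lost, with some exchange next to the phenoxide, and the phenoxide may be O-alkylated by 13 on warming. Fallback, setting out from 12: silylation (TBSCl, imidazole) gives tert-butyl(2,4-dibromo-5-{[2-(trimethylsilyl)ethoxy]methoxy}phenoxy)dimethylsilane F8. With no phenoxide present, one equivalent of n-BuLi should exchange only the bromine chelated by the SEM ether, and copper-mediated alkylation with 13 gives [2-bromo-4-(3-methylbut-2-en-1-yl)-5-{[2-(trimethylsilyl)ethoxy]methoxy}phenoxy](tert-butyl)dimethylsilane F9. Bu4NF buffered with acetic acid at 0 °C cleaves the aryl silyl ether and returns to the route at 14.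

**Step 11.** Protodeboronation of the electron-rich ortho-hydroxy boronate may outrun transmetalation, and aqueous base may open the iodolactone. Fallback, setting out from 14: the dianion generated as in step 10 is quenched with Bu3SnCl to give 4-(3-methylbut-2-en-1-yl)-2-(tributylstannyl)-5-{[2-(trimethylsilyl)ethoxy]methoxy}phenol F10. Stille coupling of F10 with 10 (Pd2(dba)3, AsPh3, CuI, NMP, rt) is neutral and base-free and returns to the route at 16.

**Step 18.** Cleavage of the aryl SEM acetals may be incomplete, or the liberated phenoxides may be hydroxymethylated by formaldehyde before it is trapped. Fallback, setting out from 26: Bu4NF at room temperature removes only the silyl ether and gives the bis-SEM alcohol F11 (26 with a free C3 hydroxyl). The two acetals are then cleaved by a Lewis acid (MgBr2·OEt2, nitromethane/ether, rt), which acts by chelation and bromide attack at the acetal carbon and not by fluoride-induced fragmentation, returning to the route at 27.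

## Further compounds

F1 | step 14 | 1-bromo-2-iodo-4-{[2-(trimethylsilyl)ethoxy]methoxy}benzene | Brc1ccc(OCOCC[Si](C)(C)C)cc1I
F2 | step 14 | (5S,6S)-3-[2-(2-bromo-5-{[2-(trimethylsilyl)ethoxy]methoxy}phenoxy)-5-(3-methylbut-2-en-1-yl)-4-{[2-(trimethylsilyl)ethoxy]methoxy}phenyl]-5-[(tert-butyldimethylsilyl)oxy]-6-methyl-6-(4-methylpent-3-en-1-yl)-5,6-dihydro-2H-pyran-2-one | CC(C)=CCC[C@]1(C)OC(=O)C(=C[C@@H]1O[Si](C)(C)C(C)(C)C)c1cc(CC=C(C)C)c(OCOCC[Si](C)(C)C)cc1Oc1cc(OCOCC[Si](C)(C)C)ccc1Br
F3 | step 14 | (11Z)-11-[(2S,3S)-2-[(tert-butyldimethylsilyl)oxy]-3-hydroxy-3,7-dimethyloct-6-en-1-ylidene]-2-(3-methylbut-2-en-1-yl)-3,7-bis{[2-(trimethylsilyl)ethoxy]methoxy}dibenzo[b,f]oxepin-10(11H)-one | CC(C)=CCC[C@](C)(O)[C@@H](O[Si](C)(C)C(C)(C)C)/C=C1\C(=O)c2ccc(OCOCC[Si](C)(C)C)cc2Oc2cc(OCOCC[Si](C)(C)C)c(CC=C(C)C)cc21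
F4 | step 14 | 11-[(2S,3S)-2-[(tert-butyldimethylsilyl)oxy]-3-hydroxy-3,7-dimethyloct-6-en-1-yl]-2-(3-methylbut-2-en-1-yl)-3,7-bis{[2-(trimethylsilyl)ethoxy]methoxy}dibenzo[b,f]oxepin-10(11H)-one, both C11 epimers | CC(C)=CCC[C@](C)(O)[C@@H](O[Si](C)(C)C(C)(C)C)CC1C(=O)c2ccc(OCOCC[Si](C)(C)C)cc2Oc2cc(OCOCC[Si](C)(C)C)c(CC=C(C)C)cc21
F5 | step 7 | methyl 2-bromo-2-[bis(2,2,2-trifluoroethoxy)phosphoryl]acetate | COC(=O)C(Br)P(=O)(OCC(F)(F)F)OCC(F)(F)F
F6 | step 7 | methyl (2E,4S,5S)-2-bromo-4-[(tert-butyldimethylsilyl)oxy]-5-hydroxy-5,9-dimethyldeca-2,8-dienoate | CC(C)=CCC[C@](C)(O)[C@@H](O[Si](C)(C)C(C)(C)C)/C=C(/Br)C(=O)OC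
F7 | step 7 | (5S,6S)-3-bromo-5-[(tert-butyldimethylsilyl)oxy]-6-methyl-6-(4-methylpent-3-en-1-yl)-5,6-dihydro-2H-pyran-2-one | CC(C)=CCC[C@]1(C)OC(=O)C(Br)=C[C@@H]1O[Si](C)(C)C(C)(C)C
F8 | step 9 | tert-butyl(2,4-dibromo-5-{[2-(trimethylsilyl)ethoxy]methoxy}phenoxy)dimethylsilane | CC(C)(C)[Si](C)(C)Oc1cc(OCOCC[Si](C)(C)C)c(Br)cc1Br
F9 | step 9 | [2-bromo-4-(3-methylbut-2-en-1-yl)-5-{[2-(trimethylsilyl)ethoxy]methoxy}phenoxy](tert-butyl)dimethylsilane | CC(C)(C)[Si](C)(C)Oc1cc(OCOCC[Si](C)(C)C)c(CC=C(C)C)cc1Br
F10 | step 11 | 4-(3-methylbut-2-en-1-yl)-2-(tributylstannyl)-5-{[2-(trimethylsilyl)ethoxy]methoxy}phenol | CCCC[Sn](CCCC)(CCCC)c1cc(CC=C(C)C)c(OCOCC[Si](C)(C)C)cc1O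
F11 | step 18 | (2S,3S) tetracyclic enol ether with free C3-OH, A4-OSEM, A5-prenyl, B4-OSEM | CC(C)=CCC[C@]1(C)OC2=C(C[C@@H]1O)c1cc(CC=C(C)C)c(OCOCC[Si](C)(C)C)cc1Oc1cc(OCOCC[Si](C)(C)C)ccc12
A1 | alternative 1 | cis-fused 6-methyl-2,7-dioxabicyclo[4.2.0]octan-3-one (enantiomer carried forward) | C[C@]12CCC(=O)O[C@H]1CO2
A2 | alternative 1 | vinyl 4-oxopentanoate | CC(=O)CCC(=O)OC=C
A3 | alternative 2 | 5-(ring A)-6-(ring B)-3-silyloxy-3,4-dihydro-2H-pyran | CC(C)=CCC[C@]1(C)OC(c2ccc(O[Si](C)(C)C(C)(C)C)cc2Br)=C(C[C@@H]1O[Si](C)(C)C(C)(C)C)c1cc(CC=C(C)C)c(O[Si](C)(C)C(C)(C)C)cc1O[Si](C)(C)C(C)(C)C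
A4 | alternative 2 | open-chain keto ester: 2-bromo-4-silyloxybenzoate of the tertiary C2 alcohol with the ring-A aryl ketone at C5 | CC(C)=CCC[C@](C)(OC(=O)c1ccc(O[Si](C)(C)C(C)(C)C)cc1Br)[C@H](CC(=O)c1cc(CC=C(C)C)c(O[Si](C)(C)C(C)(C)C)cc1O[Si](C)(C)C(C)(C)C)O[Si](C)(C)C(C)(C)C
A5 | alternative 3 | target with silyl ethers on the C3 and ring-B hydroxyls | CC(C)=CCC[C@]1(C)OC2=C(C[C@@H]1O[Si](C)(C)C(C)(C)C)c1cc(CC=C(C)C)c(O)cc1Oc1cc(O[Si](C)(C)C(C)(C)C)ccc12
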